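**Assumption:** the SMILES carries no stereodescriptor (no stereocentre, and the hindered 6,8''-biaryl axis is unspecified), so the target is taken as drawn and made racemic about the axis.

## Retrosynthetic overview

1. Target ⇐ its tetrabenzyl ether by hydrogenolysis; the 4'-OMe of the 6-linked flavone (unit 1) arrives with acacetin.
2. Key disconnection: the O1–C2 bond of the 8-linked flavone (unit 2) ⇐ a 2'-hydroxychalcone whose only free phenol on that ring sits next to the biaryl axis, so closure can only give the 8-linked isomer.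
3. Chalcone ⇐ biaryl methyl ketone + 4-(benzyloxy)benzaldehyde (Claisen–Schmidt).
4. Biaryl axis ⇐ 6-iodo-7-O-benzylacacetin + 3'-iodo-2'-hydroxy-4',6'-bis(benzyloxy)acetophenone (one-pot borylation/Suzuki).
5. Ring order: both rings of unit 1 are bought (acacetin), then the biaryl bond, then the pyranone of unit 2 last.

## Route

Step 1
Reactants: 1 acacetin (5,7-dihydroxy-2-(4-methoxyphenyl)-4H-chromen-4-one)
Product: 2 7-(benzyloxy)-5-hydroxy-2-(4-methoxyphenyl)-4H-chromen-4-one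
Conditions: BnBr (1.1 equiv), K2CO3 (1.5 equiv), DMF, 25 °C
Reagents that add atoms: benzyl bromide, BrCc1ccccc1
Why: Williamson ether synthesis in which the acidic, unhindered 7-OH reacts while the 5-OH is held in a hydrogen bond to the C4 carbonyl, so one equivalent of benzyl bromide alkylates O7 only.

Step 2
Reactants: 2 7-(benzyloxy)-5-hydroxy-2-(4-methoxyphenyl)-4H-chromen-4-one
Product: 3 7-(benzyloxy)-5-hydroxy-6-iodo-2-(4-methoxyphenyl)-4H-chromen-4-one
Conditions: BnMe3N·ICl2 (1.1 equiv), CaCO3, CH2Cl2–MeOH, 25 °C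
Reagents that add atoms: benzyltrimethylammonium dichloroiodate, C[N+](C)(C)Cc1ccccc1.Cl[I-]Cl
Why: Electrophilic aromatic iodination directed ortho to the free chelated 5-OH, which with O7 alkylated is the known way to put iodine on C6 and not C8 of a 5-hydroxy-7-alkoxyflavone, the anisyl ring being deactivated by the pyranone.

Step 3
Reactants: 4 2'-hydroxy-4',6'-bis(benzyloxy)acetophenone (1-[2,4-bis(benzyloxy)-6-hydroxyphenyl]ethan-1-one)
Product: 5 1-[4,6-bis(benzyloxy)-2-hydroxy-3-iodophenyl]ethan-1-one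
Conditions: BnMe3N·ICl2 (1.05 equiv), CaCO3, CH2Cl2–MeOH, 25 °C
Reagents that add atoms: benzyltrimethylammonium dichloroiodate, C[N+](C)(C)Cc1ccccc1.Cl[I-]Cl
Why: Electrophilic aromatic iodination ortho to the free phenol (C3), the same regiochemistry that gives the known 3'-iodo-2'-hydroxy-4',6'-dialkoxyacetophenones used for 8-substituted flavones.

Step 4
Reactants: 3 7-(benzyloxy)-5-hydroxy-6-iodo-2-(4-methoxyphenyl)-4H-chromen-4-one; 5 1-[4,6-bis(benzyloxy)-2-hydroxy-3-iodophenyl]ethan-1-one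
Product: 7 6-[3-acetyl-4,6-bis(benzyloxy)-2-hydroxyphenyl]-7-(benzyloxy)-5-hydroxy-2-(4-methoxyphenyl)-4H-chromen-4-one, via flavone-6-boronic acid pinacol ester 6 (not isolated)
Conditions: 3, B2pin2 (1.05 equiv), KOAc, Pd2(dba)3 (2.5 mol%), SPhos (10 mol%), 1,4-dioxane, 90 °C; then 5 (0.9 equiv), aq. K3PO4, 100 °C
Reagents that add atoms: bis(pinacolato)diboron, CC1(C)OB(OC1(C)C)B1OC(C)(C)C(C)(C)O1 (its boryl group is carried by 6 only and is lost again on the way to 7)
Why: Miyaura borylation followed in the same flask by Suzuki–Miyaura cross-coupling, for which SPhos-ligated zerovalent palladium is a proven system for tetra-ortho-substituted biaryls bearing ortho oxygen groups and tolerates phenols, the ketone and benzyl ethers; the new axis forms without stereocontrol.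

Step 5
Reactants: 7 6-[3-acetyl-4,6-bis(benzyloxy)-2-hydroxyphenyl]-7-(benzyloxy)-5-hydroxy-2-(4-methoxyphenyl)-4H-chromen-4-one; 8 4-(benzyloxy)benzaldehyde
Product: 9 7-(benzyloxy)-6-{4,6-bis(benzyloxy)-3-[(2E)-3-[4-(benzyloxy)phenyl]prop-2-enoyl]-2-hydroxyphenyl}-5-hydroxy-2-(4-methoxyphenyl)-4H-chromen-4-one
Conditions: 8 (1.5 equiv), KOH (50% aq.), EtOH–THF, 0 to 25 °C; then dilute HCl
Reagents that add atoms: none
Why: Claisen–Schmidt (crossed aldol) condensation in which the acetyl group is the only enolisable carbonyl and the aldehyde cannot enolise, E1cB dehydration gives the E-enone, and the flavone of unit 1 is shielded from hydroxide as its 5-phenoxide.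

Step 6
Reactants: 9 7-(benzyloxy)-6-{4,6-bis(benzyloxy)-3-[(2E)-3-[4-(benzyloxy)phenyl]prop-2-enoyl]-2-hydroxyphenyl}-5-hydroxy-2-(4-methoxyphenyl)-4H-chromen-4-one
Product: 11 5,7-bis(benzyloxy)-8-[7-(benzyloxy)-5-hydroxy-2-(4-methoxyphenyl)-4-oxo-4H-chromen-6-yl]-2-[4-(benzyloxy)phenyl]-4H-chromen-4-one, via flavanone 10 (not isolated)
Conditions: 4CzIPN (2 mol%), Co(dmgH)2(py)Cl (5 mol%), Cs2CO3 (20 mol%), degassed DMF–MeCN, 450 nm LEDs, 25 °C, Ar, H2 vented
Reagents that add atoms: none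
Why: Proposed new method: catalytic base turns the only free phenol of that ring into a phenoxide that adds 6-endo to the enone (oxa-Michael) to form the O1–C2 bond and the flavanone enolate, excited 4CzIPN oxidises this enolate to the C3 radical, and the divalent cobaloxime removes the weak C2–H as a hydrogen atom to give the C2=C3 bond and a cobalt hydride that releases H2, so no external oxidant touches the benzyl ethers or electron-rich rings and the transient C2 stereocentre is erased; the closest known reaction types are photoredox/cobaloxime acceptorless desaturation of carbonyl compounds and the base-mediated chalcone-to-flavanone oxa-Michael cyclisation.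

Step 7
Reactants: 11 5,7-bis(benzyloxy)-8-[7-(benzyloxy)-5-hydroxy-2-(4-methoxyphenyl)-4-oxo-4H-chromen-6-yl]-2-[4-(benzyloxy)phenyl]-4H-chromen-4-one
Product: 12 5,7-dihydroxy-8-[5,7-dihydroxy-2-(4-methoxyphenyl)-4-oxo-4H-chromen-6-yl]-2-(4-hydroxyphenyl)-4H-chromen-4-one (CNP0302154.0)
Conditions: H2 (1 atm), Pd(OH)2/C, THF–MeOH, 25 °C
Reagents that add atoms: none
Why: Catalytic hydrogenolysis cleaves the four benzyl aryl ethers while the aryl methyl ether, both flavone C2=C3 bonds and the biaryl are inert at 1 atm and room temperature.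

## Compound list

1 | acacetin, 5,7-dihydroxy-2-(4-methoxyphenyl)-4H-chromen-4-one | COc1ccc(cc1)-c1cc(=O)c2c(O)cc(O)cc2o1 | starting material
2 | 7-(benzyloxy)-5-hydroxy-2-(4-methoxyphenyl)-4H-chromen-4-one | COc1ccc(cc1)-c1cc(=O)c2c(O)cc(OCc3ccccc3)cc2o1 | intermediate
3 | 7-(benzyloxy)-5-hydroxy-6-iodo-2-(4-methoxyphenyl)-4H-chromen-4-one | COc1ccc(cc1)-c1cc(=O)c2c(O)c(I)c(OCc3ccccc3)cc2o1 | intermediate
4 | 2'-hydroxy-4',6'-bis(benzyloxy)acetophenone, 1-[2,4-bis(benzyloxy)-6-hydroxyphenyl]ethan-1-one | CC(=O)c1c(O)cc(OCc2ccccc2)cc1OCc1ccccc1 | starting material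
5 | 1-[4,6-bis(benzyloxy)-2-hydroxy-3-iodophenyl]ethan-1-one | CC(=O)c1c(O)c(I)c(OCc2ccccc2)cc1OCc1ccccc1 | intermediate
6 | 7-(benzyloxy)-5-hydroxy-2-(4-methoxyphenyl)-6-(4,4,5,5-tetramethyl-1,3,2-dioxaborolan-2-yl)-4H-chromen-4-one (not isolated) | COc1ccc(cc1)-c1cc(=O)c2c(O)c(B3OC(C)(C)C(C)(C)O3)c(OCc3ccccc3)cc2o1 | intermediate
7 | 6-[3-acetyl-4,6-bis(benzyloxy)-2-hydroxyphenyl]-7-(benzyloxy)-5-hydroxy-2-(4-methoxyphenyl)-4H-chromen-4-one, racemic about the biaryl axis | COc1ccc(cc1)-c1cc(=O)c2c(O)c(c(OCc3ccccc3)cc2o1)-c1c(O)c(C(C)=O)c(OCc2ccccc2)cc1OCc1ccccc1 | intermediate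
8 | 4-(benzyloxy)benzaldehyde | O=Cc1ccc(OCc2ccccc2)cc1 | starting material
9 | 7-(benzyloxy)-6-{4,6-bis(benzyloxy)-3-[(2E)-3-[4-(benzyloxy)phenyl]prop-2-enoyl]-2-hydroxyphenyl}-5-hydroxy-2-(4-methoxyphenyl)-4H-chromen-4-one, racemic about the axis | COc1ccc(cc1)-c1cc(=O)c2c(O)c(c(OCc3ccccc3)cc2o1)-c1c(O)c(C(=O)/C=C/c2ccc(OCc3ccccc3)cc2)c(OCc2ccccc2)cc1OCc1ccccc1 | intermediate
10 | 5,7-bis(benzyloxy)-8-[7-(benzyloxy)-5-hydroxy-2-(4-methoxyphenyl)-4-oxo-4H-chromen-6-yl]-2-[4-(benzyloxy)phenyl]-2,3-dihydro-4H-chromen-4-one (flavanone, not isolated, C2 not controlled) | COc1ccc(cc1)-c1cc(=O)c2c(O)c(c(OCc3ccccc3)cc2o1)-c1c(OCc2ccccc2)cc(OCc2ccccc2)c2C(=O)CC(Oc12)c1ccc(OCc2ccccc2)cc1 | intermediate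
11 | 5,7-bis(benzyloxy)-8-[7-(benzyloxy)-5-hydroxy-2-(4-methoxyphenyl)-4-oxo-4H-chromen-6-yl]-2-[4-(benzyloxy)phenyl]-4H-chromen-4-one, racemic about the axis | COc1ccc(cc1)-c1cc(=O)c2c(O)c(c(OCc3ccccc3)cc2o1)-c1c(OCc2ccccc2)cc(OCc2ccccc2)c2c(=O)cc(oc12)-c1ccc(OCc2ccccc2)cc1 | intermediate
12 | 5,7-dihydroxy-8-[5,7-dihydroxy-2-(4-methoxyphenyl)-4-oxo-4H-chromen-6-yl]-2-(4-hydroxyphenyl)-4H-chromen-4-one (CNP0302154.0) | COc1ccc(-c2cc(=O)c3c(O)c(-c4c(O)cc(O)c5c(=O)cc(-c6ccc(O)cc6)oc45)c(O)cc3o2)cc1 | target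

## Step count and risks

Total steps: 7 (products isolated: 2, 3, 5, 7, 9, 11, 12). Longest linear sequence: 6 steps (1 → 2 → 3 → 7 → 9 → 11 → 12).

Steps most likely to fail:

**Step 4.** The one-pot borylation/Suzuki must build a tetra-ortho-substituted biaryl next to two free phenols, and boronate 6 may protodeboronate. The fallback uses known copper chemistry in place of palladium and boron. It sets out from 3 and 5, whose chelated phenols are capped (NaH, MOMCl, DMF) to give 7-(benzyloxy)-6-iodo-5-(methoxymethoxy)-2-(4-methoxyphenyl)-4H-chromen-4-one F1 and 1-[4,6-bis(benzyloxy)-3-iodo-2-(methoxymethoxy)phenyl]ethan-1-one F2. A mixed Ullmann reductive coupling (activated Cu powder, DMF, 150 °C, homodimers removed by chromatography) joins them to 6-[3-acetyl-4,6-bis(benzyloxy)-2-(methoxymethoxy)phenyl]-7-(benzyloxy)-5-(methoxymethoxy)-2-(4-methoxyphenyl)-4H-chromen-4-one F3. Cleaving both acetals (HCl, MeOH–THF, 50 °C) comes back to the route at 7.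

**Step 5.** The Claisen–Schmidt condensation runs on a crowded ketone in the presence of a base-sensitive flavone. The fallback changes the order of bond formation. It sets out from 5, which is condensed first with 8 (KOH, EtOH, 25 °C) to (2E)-1-[4,6-bis(benzyloxy)-2-hydroxy-3-iodophenyl]-3-[4-(benzyloxy)phenyl]prop-2-en-1-one F4. F4 is then coupled with boronate 6, made in the flask from 3 as in step 4 (Pd2(dba)3, SPhos, K3PO4, dioxane–H2O, 90 °C), and comes back to the route at 9; any flavanone formed from the chalcone under these conditions converges in step 6.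

**Step 6.** This is the proposed new method; phenoxide absorption, competing phenol oxidation, or hydrogen-atom transfer from the cobalt hydride to the enone may spoil it. The fallback uses known chemistry and a redox-neutral ring closure. It sets out from 7, whose lithium enolate is C-acylated (LiN(SiMe3)2, 5 equiv, THF, −78 °C, then 4-(benzyloxy)benzoyl chloride) to 1-[2,4-bis(benzyloxy)-5-[7-(benzyloxy)-5-hydroxy-2-(4-methoxyphenyl)-4-oxo-4H-chromen-6-yl]-6-hydroxyphenyl]-3-[4-(benzyloxy)phenyl]propane-1,3-dione F5. Acid cyclodehydration (TsOH, toluene, 80 °C) closes the same O1–C2 bond through the same single free phenol and comes back to the route at 11.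

## Further compounds

F1 | step 4 | 7-(benzyloxy)-6-iodo-5-(methoxymethoxy)-2-(4-methoxyphenyl)-4H-chromen-4-one | COc1ccc(cc1)-c1cc(=O)c2c(OCOC)c(I)c(OCc3ccccc3)cc2o1
F2 | step 4 | 1-[4,6-bis(benzyloxy)-3-iodo-2-(methoxymethoxy)phenyl]ethan-1-one | CC(=O)c1c(OCOC)c(I)c(OCc2ccccc2)cc1OCc1ccccc1
F3 | step 4 | 6-[3-acetyl-4,6-bis(benzyloxy)-2-(methoxymethoxy)phenyl]-7-(benzyloxy)-5-(methoxymethoxy)-2-(4-methoxyphenyl)-4H-chromen-4-one | COc1ccc(cc1)-c1cc(=O)c2c(OCOC)c(c(OCc3ccccc3)cc2o1)-c1c(OCOC)c(C(C)=O)c(OCc2ccccc2)cc1OCc1ccccc1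
F4 | step 5 | (2E)-1-[4,6-bis(benzyloxy)-2-hydroxy-3-iodophenyl]-3-[4-(benzyloxy)phenyl]prop-2-en-1-one | O=C(/C=C/c1ccc(OCc2ccccc2)cc1)c1c(O)c(I)c(OCc2ccccc2)cc1OCc1ccccc1
F5 | step 6 | 1-[2,4-bis(benzyloxy)-5-[7-(benzyloxy)-5-hydroxy-2-(4-methoxyphenyl)-4-oxo-4H-chromen-6-yl]-6-hydroxyphenyl]-3-[4-(benzyloxy)phenyl]propane-1,3-dione | COc1ccc(cc1)-c1cc(=O)c2c(O)c(c(OCc3ccccc3)cc2o1)-c1c(O)c(C(=O)CC(=O)c2ccc(OCc3ccccc3)cc2)c(OCc2ccccc2)cc1OCc1ccccc1
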